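**Plan**
- Retrosynthesis: the C5 hydroperoxide and the C4=C15 alkene come from an ene reaction of a C4=C5 alkene; the angelate, the C3 carbinol and the C4=C5 bond lead back to methyl 3-oxoeudesm-11(13)-en-12-oate.
- That ketone is cut at C4–C5 and C6–C7 in one operation, giving an open-chain α-iodoethyl ketone.
- Enabling feature: C10 is already quaternary (it carries C14) and holds the C5=C6 vinyl group between a C1–C4 arm ending in a C4 α-keto radical precursor and a C9–C7 arm ending in a C7=C11 enoate with bromine on C13, so two 6-exo closures give rings A and B.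
- The chain is cut at C10–C1 (SN2′ alkylation of geranyl phosphate by a C1–C4/C15 Grignard fragment) and at C7–C11 (Morita–Baylis–Hillman reaction on the aldehyde from the geranyl tail).
- Forward: chain assembly (steps 1–11); ring A then ring B in one radical chain (step 12); enone, 3β-alcohol, angelate, hydroperoxide (steps 13–16).
- Stereochemistry: C10 from the chiral copper–carbene catalyst; C7 from the chair closure of ring B relative to C10; C3 from hydride delivery anti to C14; C5 from singlet-oxygen attack anti to C14; the Z-angelate from angelic acid.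

Key step: step 12

Remarks on the chemistry: eudesmane numbering is used also for open-chain compounds (C14 = methyl on C10, C15 = methyl on C4, C11–C13 = acrylate unit); β is the face of C14. The ligand enantiomer in step 5 is assumed to be the one that gives the 6S centre of 8. Centres that are destroyed later (carbinol carbons in 3–14, C4 in 15, C4 and C5 in 16) are carried as mixtures.

Step 1
Reactants: 1 3-bromopropan-1-ol
Product: 2 3-bromopropanal
Conditions: Dess–Martin periodinane, CH2Cl2, 0 °C to rt; used crude
Reagents that add atoms: none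
Why: Dess–Martin oxidation stops at the aldehyde under non-basic conditions, so the β-bromo aldehyde should not lose HBr before it is used.

Step 2
Reactants: 2 3-bromopropanal
Product: 3 5-bromopent-1-en-3-ol (racemic)
Conditions: CH2=CHMgBr, THF, −78 °C; H2O
Reagents that add atoms: vinylmagnesium bromide, C=C[Mg]Br
Why: Grignard 1,2-addition to the aldehyde at −78 °C is much faster than any reaction at the primary bromide, and the racemic carbinol centre is removed in step 11.

Step 3
Reactants: 3 5-bromopent-1-en-3-ol
Product: 4 [(5-bromopent-1-en-3-yl)oxy](tert-butyl)dimethylsilane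
Conditions: TBSCl, imidazole, DMF, rt
Reagents that add atoms: tert-butyldimethylsilyl chloride, CC(C)(C)[Si](C)(C)Cl
Why: Silyl ether protection of the secondary alcohol removes the only acidic proton before the Grignard reagent is made.

Step 4
Reactants: 5 geraniol
Product: 6 geranyl diethyl phosphate
Conditions: ClP(O)(OEt)2, pyridine, CH2Cl2, 0 °C
Reagents that add atoms: diethyl chlorophosphate, CCOP(=O)(Cl)OCC
Why: Phosphorylation of the primary allylic alcohol installs the leaving group needed for copper-catalysed allylic substitution and leaves the E-alkene untouched.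

Step 5
Reactants: 4 [(5-bromopent-1-en-3-yl)oxy](tert-butyl)dimethylsilane; 6 geranyl diethyl phosphate
Product: 8 tert-butyl{[(6S)-6-ethenyl-6,10-dimethylundeca-1,9-dien-3-yl]oxy}dimethylsilane, via silyloxypentenylmagnesium bromide 7 (not isolated)
Conditions: Mg, THF, rt; then 6, CuCl (5 mol %), chiral sulfonate-bearing imidazolinium salt (carbene precursor, 6 mol %), THF, −60 to −30 °C; H2O
Reagents that add atoms: none
Why: Copper-catalysed enantioselective allylic alkylation delivers the alkyl group to the γ-carbon (SN2′), creating quaternary C10 with its vinyl group; the chiral carbene ligand distinguishes the γ-methyl from the γ-alkyl chain and its enantiomer is chosen to give 6S.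

Step 6
Reactants: 8 tert-butyl{[(6S)-6-ethenyl-6,10-dimethylundeca-1,9-dien-3-yl]oxy}dimethylsilane
Product: 9 tert-butyl{[(6S)-8-(3,3-dimethyloxiran-2-yl)-6-ethenyl-6-methyloct-1-en-3-yl]oxy}dimethylsilane
Conditions: mCPBA (1.05 equiv), CH2Cl2, −20 to 0 °C
Reagents that add atoms: meta-chloroperoxybenzoic acid, OOC(=O)c1cccc(Cl)c1
Why: Prilezhaev epoxidation should select the electron-rich trisubstituted alkene over the two monosubstituted vinyl groups, and the epoxide centre is lost in step 7.

Step 7
Reactants: 9 tert-butyl{[(6S)-8-(3,3-dimethyloxiran-2-yl)-6-ethenyl-6-methyloct-1-en-3-yl]oxy}dimethylsilane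
Product: 10 (4R)-7-[(tert-butyldimethylsilyl)oxy]-4-ethenyl-4-methylnon-8-enal
Conditions: H5IO6, THF/Et2O, 0 °C
Reagents that add atoms: none
Why: Periodic acid opens the epoxide and performs the glycol cleavage in one flask, releasing acetone and the aldehyde that becomes C7, while the silyl ether and vinyl groups are inert at 0 °C.

Step 8
Reactants: 10 (4R)-7-[(tert-butyldimethylsilyl)oxy]-4-ethenyl-4-methylnon-8-enal; 11 methyl acrylate
Product: 12 methyl (6S)-9-[(tert-butyldimethylsilyl)oxy]-6-ethenyl-3-hydroxy-6-methyl-2-methylideneundec-10-enoate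
Conditions: DABCO (1 equiv), methyl acrylate (excess), MeOH, rt, several days
Reagents that add atoms: none
Why: The Morita–Baylis–Hillman reaction of the unhindered aliphatic aldehyde attaches C11–C13 and the ester, and the new carbinol configuration is lost in step 9.

Step 9
Reactants: 12 methyl (6S)-9-[(tert-butyldimethylsilyl)oxy]-6-ethenyl-3-hydroxy-6-methyl-2-methylideneundec-10-enoate
Product: 13 methyl (2Z,6S)-2-(bromomethyl)-9-[(tert-butyldimethylsilyl)oxy]-6-ethenyl-6-methylundeca-2,10-dienoate
Conditions: NBS, Me2S, CH2Cl2, −20 to 0 °C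
Reagents that add atoms: N-bromosuccinimide, O=C1CCC(=O)N1Br
Why: Corey–Kim-type activation of the hydroxyl as an alkoxysulfonium salt lets bromide enter at C13 with allylic transposition (SN2′), giving the conjugated Z-2-(bromomethyl)enoate that is the usual outcome for such adducts.

Step 10
Reactants: 13 methyl (2Z,6S)-2-(bromomethyl)-9-[(tert-butyldimethylsilyl)oxy]-6-ethenyl-6-methylundeca-2,10-dienoate
Product: 14 methyl (2Z,6S)-2-(bromomethyl)-6-ethenyl-9-hydroxy-6-methylundeca-2,10-dienoate
Conditions: aq. HF, MeCN, 0 °C to rt
Reagents that add atoms: none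
Why: Acidic fluoride desilylation frees the vinyl carbinol without any basic or nucleophilic species that would attack the allylic bromide.

Step 11
Reactants: 14 methyl (2Z,6S)-2-(bromomethyl)-6-ethenyl-9-hydroxy-6-methylundeca-2,10-dienoate
Product: 15 methyl (2Z,6S)-2-(bromomethyl)-6-ethenyl-10-iodo-6-methyl-9-oxoundec-2-enoate (both C4 epimers)
Conditions: [(η5-C5Me5)IrCl2]2 (2 mol %), 2,2-diiodo-5,5-dimethylcyclohexane-1,3-dione, THF/H2O, rt, dark
Reagents that add atoms: 2,2-diiodo-5,5-dimethylcyclohexane-1,3-dione, CC1(C)CC(=O)C(I)(I)C(=O)C1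
Why: Tandem iridium-catalysed 1,3-hydride shift and electrophilic iodination of the vinyl carbinol places iodine only on the former internal alkene carbon (C4, not C2), a regiochemistry that direct iodination of an ethyl ketone could not give.

Step 12
Reactants: 15 methyl (2Z,6S)-2-(bromomethyl)-6-ethenyl-10-iodo-6-methyl-9-oxoundec-2-enoate
Product: 16 methyl 3-oxoeudesm-11(13)-en-12-oate (10β-methyl, 7β-acrylate branch; trans-fused 4α-methyl isomer drawn, formed with its C4 and C5 epimers)
Conditions: Bu3SnSnBu3 (1.1 equiv), hν (sunlamp, Pyrex), PhH (0.01 M), 30 °C; KF work-up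
Reagents that add atoms: none
Why: Proposed new method: stannyl radicals from photolysed ditin abstract iodine from the α-iodoketone; the electrophilic C4 radical adds 6-exo-trig to C5 of the vinyl group (ring A), the nucleophilic primary C6 radical adds 6-exo-trig to C7 of the electron-poor enoate (ring B), and the C11 radical expels the C13 bromine atom, which ditin converts into Bu3SnBr and a new stannyl radical, so C4–C5, C6–C7 and the C11=C13 acrylate form in one chain. The closest known reactions are ditin-mediated iodine-atom-transfer cyclisations of α-iodo ketones onto terminal alkenes and radical addition–β-bromide elimination on 2-(bromomethyl)acrylates; their combination in one cascade has not been shown. Ring A should close through a cyclohexanone-like chair that keeps the oxoallyl radical conjugated, and ring B through a chair with the enoate branch equatorial. C4 and C5 are not controlled and need not be, because both become sp2 in step 13; C7 is set relative to C10 because in the trans-fused intermediate C1 and C4 are equatorial on ring B and C14 is axial, so the equatorial C7 branch ends up cis to C14. The step needs 6-exo rather than 7-endo attack in the first closure (favoured by the monosubstituted alkene and the fully substituted C10 next to C5) and iodine abstraction ahead of bromine abstraction (favoured by the weak C–I bond next to the carbonyl); the irreversible loss of bromine keeps the C11 radical from reacting further.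

Step 13
Reactants: 16 methyl 3-oxoeudesm-11(13)-en-12-oate (epimer mixture)
Product: 18 methyl 3-oxoeudesma-4,11(13)-dien-12-oate, via trimethylsilyl enol ether 17 (not isolated)
Conditions: Me3SiCl, NaI, Et3N, MeCN, rt; then Pd(OAc)2 (1.1 equiv), MeCN, rt
Reagents that add atoms: none
Why: Thermodynamic silylation should give the more substituted C3–C4 enol ether from every C4/C5 epimer, and Saegusa–Ito oxidation (palladation at C4, β-hydride elimination of H5) converts them all into one 4-en-3-one.

Step 14
Reactants: 18 methyl 3-oxoeudesma-4,11(13)-dien-12-oate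
Product: 19 methyl 3β-hydroxyeudesma-4,11(13)-dien-12-oate
Conditions: NaBH4, CeCl3·7H2O, MeOH, −40 °C
Reagents that add atoms: none
Why: Luche reduction gives 1,2-reduction of the enone with hydride entering axially on the α-face opposite C14, which should give the pseudo-equatorial 3β-alcohol and leave the acrylate untouched.

Step 15
Reactants: 19 methyl 3β-hydroxyeudesma-4,11(13)-dien-12-oate; 20 angelic acid
Product: 22 methyl 3β-[(2Z)-2-methylbut-2-enoyloxy]eudesma-4,11(13)-dien-12-oate, via mixed anhydride 21 (not isolated)
Conditions: 2,4,6-trichlorobenzoyl chloride, Et3N, toluene, rt; then 19, DMAP, toluene, 40–60 °C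
Reagents that add atoms: none
Why: Yamaguchi esterification through the mixed anhydride acylates the hindered allylic alcohol with retention at C3 and is the usual way to avoid isomerisation of the angelate to the tiglate.

Step 16
Reactants: 22 methyl 3β-[(2Z)-2-methylbut-2-enoyloxy]eudesma-4,11(13)-dien-12-oate
Product: 23 methyl 3β-[(2Z)-2-methylbut-2-enoyloxy]-5α-hydroperoxyeudesma-4(15),11(13)-dien-12-oate
Conditions: O2, hν (visible), tetraphenylporphyrin (cat.), CH2Cl2, −20 °C
Reagents that add atoms: oxygen, O=O
Why: In this Schenck ene reaction singlet oxygen should attack the tetrasubstituted C4=C5 alkene on the α-face opposite C14 and the 3β-ester, where the only well-aligned and non-deactivated allylic hydrogens are on C15, so oxygen bonds to C5 (5α-OOH) and the alkene shifts to C4=C15; the acrylate and angelate alkenes are too electron-poor to react.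

**Compound list**
1 | 3-bromopropan-1-ol | OCCCBr | starting material
2 | 3-bromopropanal | O=CCCBr | intermediate
3 | 5-bromopent-1-en-3-ol (racemic) | C=CC(O)CCBr | intermediate
4 | [(5-bromopent-1-en-3-yl)oxy](tert-butyl)dimethylsilane (racemic) | C=CC(CCBr)O[Si](C)(C)C(C)(C)C | intermediate
5 | geraniol | CC(C)=CCC/C(C)=C/CO | starting material
6 | geranyl diethyl phosphate | CC(C)=CCC/C(C)=C/COP(=O)(OCC)OCC | intermediate
7 | {3-[(tert-butyldimethylsilyl)oxy]pent-4-en-1-yl}magnesium bromide | C=CC(CC[Mg]Br)O[Si](C)(C)C(C)(C)C | intermediate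
8 | tert-butyl{[(6S)-6-ethenyl-6,10-dimethylundeca-1,9-dien-3-yl]oxy}dimethylsilane (3RS) | C=C[C@](C)(CCC(O[Si](C)(C)C(C)(C)C)C=C)CCC=C(C)C | intermediate
9 | tert-butyl{[(6S)-8-(3,3-dimethyloxiran-2-yl)-6-ethenyl-6-methyloct-1-en-3-yl]oxy}dimethylsilane | C=C[C@](C)(CCC(O[Si](C)(C)C(C)(C)C)C=C)CCC1OC1(C)C | intermediate
10 | (4R)-7-[(tert-butyldimethylsilyl)oxy]-4-ethenyl-4-methylnon-8-enal (7RS) | C=C[C@](C)(CCC(O[Si](C)(C)C(C)(C)C)C=C)CCC=O | intermediate
11 | methyl acrylate | C=CC(=O)OC | starting material
12 | methyl (6S)-9-[(tert-butyldimethylsilyl)oxy]-6-ethenyl-3-hydroxy-6-methyl-2-methylideneundec-10-enoate (3RS,9RS) | C=C[C@](C)(CCC(O[Si](C)(C)C(C)(C)C)C=C)CCC(O)C(=C)C(=O)OC | intermediate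
13 | methyl (2Z,6S)-2-(bromomethyl)-9-[(tert-butyldimethylsilyl)oxy]-6-ethenyl-6-methylundeca-2,10-dienoate (9RS) | C=C[C@](C)(CCC(O[Si](C)(C)C(C)(C)C)C=C)CC/C=C(\CBr)C(=O)OC | intermediate
14 | methyl (2Z,6S)-2-(bromomethyl)-6-ethenyl-9-hydroxy-6-methylundeca-2,10-dienoate (9RS) | C=C[C@](C)(CCC(O)C=C)CC/C=C(\CBr)C(=O)OC | intermediate
15 | methyl (2Z,6S)-2-(bromomethyl)-6-ethenyl-10-iodo-6-methyl-9-oxoundec-2-enoate (10RS) | C=C[C@](C)(CCC(=O)C(C)I)CC/C=C(\CBr)C(=O)OC | intermediate
16 | methyl 3-oxoeudesm-11(13)-en-12-oate (trans-fused, 4α-methyl isomer; C4/C5 epimers accompany it) | C=C(C(=O)OC)[C@@H]1CC[C@@]2(C)CCC(=O)[C@@H](C)[C@@H]2C1 | intermediate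
17 | methyl 3-(trimethylsilyloxy)eudesma-3,11(13)-dien-12-oate (5αH isomer drawn) | C=C(C(=O)OC)[C@@H]1CC[C@@]2(C)CCC(O[Si](C)(C)C)=C(C)[C@@H]2C1 | intermediate
18 | methyl 3-oxoeudesma-4,11(13)-dien-12-oate | C=C(C(=O)OC)[C@@H]1CC[C@@]2(C)CCC(=O)C(C)=C2C1 | intermediate
19 | methyl 3β-hydroxyeudesma-4,11(13)-dien-12-oate | C=C(C(=O)OC)[C@@H]1CC[C@@]2(C)CC[C@H](O)C(C)=C2C1 | intermediate
20 | angelic acid, (2Z)-2-methylbut-2-enoic acid | C/C=C(/C)C(=O)O | starting material
21 | (2Z)-2-methylbut-2-enoic 2,4,6-trichlorobenzoic anhydride | C/C=C(/C)C(=O)OC(=O)c1c(Cl)cc(Cl)cc1Cl | intermediate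
22 | methyl 3β-[(2Z)-2-methylbut-2-enoyloxy]eudesma-4,11(13)-dien-12-oate | C=C(C(=O)OC)[C@@H]1CC[C@@]2(C)CC[C@H](OC(=O)/C(C)=C\C)C(C)=C2C1 | intermediate
23 | methyl 3β-[(2Z)-2-methylbut-2-enoyloxy]-5α-hydroperoxyeudesma-4(15),11(13)-dien-12-oate | C=C(C(=O)OC)[C@@H]1CC[C@@]2(C)CC[C@H](OC(=O)/C(C)=C\C)C(=C)[C@]2(OO)C1 | target

**Step count**
Total: 16 steps. Longest linear sequence: 15 steps (steps 1–3 and 5–16; step 4 is the one-step side branch).

**Steps most likely to fail**

Step 12 (the proposed new method). The risks lie in the chain itself: the C4 radical may add to the terminal vinyl carbon (7-endo) instead of C5; stannyl radicals may remove the allylic bromine before the iodine; and the cis-fused C6 radical may close ring B through the alternative chair, which would erode the C7/C10 relation. The fallback uses known reactions only, closes one ring at a time, sets out from 12 and comes back at 16.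
- Acetylation of 12 (Ac2O, pyridine) should give methyl (6S)-3-acetoxy-9-[(tert-butyldimethylsilyl)oxy]-6-ethenyl-6-methyl-2-methylideneundec-10-enoate F1.
- Aqueous HF in MeCN should give the vinyl carbinol methyl (6R)-3-acetoxy-6-ethenyl-9-hydroxy-6-methyl-2-methylideneundec-10-enoate F2.
- The iridium-catalysed isomerisation–iodination of step 11 should give methyl (6S)-3-acetoxy-6-ethenyl-10-iodo-6-methyl-2-methylidene-9-oxoundecanoate F3, whose untransposed acrylate is no 6-exo acceptor.
- Catalytic Bu3SnSnBu3 and light should then effect a plain iodine-atom-transfer cyclisation (the C6 radical takes iodine from F3) to methyl 3-acetoxy-5-[2-(iodomethyl)-1,3-dimethyl-4-oxocyclohexyl]-2-methylidenepentanoate F4, from which the isomer with H5 anti to C14 is separated.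
- MgBr2·OEt2 should convert the allylic acetate with transposition into methyl (2Z)-2-(bromomethyl)-5-[2-(iodomethyl)-1,3-dimethyl-4-oxocyclohexyl]pent-2-enoate F5.
- A tin-mediated 6-exo cyclisation of the primary iodide with loss of bromine (Bu3SnSnBu3, hν) should close ring B on the ring-fusion isomer already selected and give 16.

Step 5. The enantioselectivity and the SN2′/SN2 ratio may erode, because the two γ-substituents of the geranyl unit differ little and the Grignard reagent carries a Lewis-basic silyl ether; Wurtz coupling may also occur while the reagent is made. The fallback changes the nucleophile and how it is made, sets out from geraniol 5 and comes back at 8; steps 1–3 are then not needed.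
- Geraniol is converted (MsCl, Et3N; LiCl) into (2E)-1-chloro-3,7-dimethylocta-2,6-diene F6.
- The silyl ether of commercial penta-1,4-dien-3-ol, tert-butyldimethyl(penta-1,4-dien-3-yloxy)silane F7, used in excess, is hydroborated once with 9-borabicyclo[3.3.1]nonane to 9-{3-[(tert-butyldimethylsilyl)oxy]pent-4-en-1-yl}-9-borabicyclo[3.3.1]nonane F8.
- Copper-catalysed γ-selective enantioselective allyl–alkyl coupling of F6 with F8 (CuCl, chiral phenol-bearing imidazolinium salt, KOMe) should give 8.

Step 11. The iridium hydride may be intercepted by the allylic bromide, the bromide may solvolyse in the aqueous medium, or the doubly labile product may lose HI during the reaction. The fallback separates oxidation from regiospecific iodination and avoids water and metal hydrides; it sets out from 14 and comes back at 15.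
- Dess–Martin oxidation of 14 should give the vinyl ketone methyl (2Z,6S)-2-(bromomethyl)-6-ethenyl-6-methyl-9-oxoundeca-2,10-dienoate F9.
- Conjugate reduction with catecholborane (THF, rt), which leaves the enoate, the bromide and the isolated vinyl group alone, should give the boron enolate methyl (2Z,6S,9Z)-9-[(1,3,2-benzodioxaborol-2-yl)oxy]-2-(bromomethyl)-6-ethenyl-6-methylundeca-2,9-dienoate F10.
- N-Iodosuccinimide should iodinate F10 at C4 only and give 15.

**Further compounds**
F1 | step 12 | methyl (6S)-3-acetoxy-9-[(tert-butyldimethylsilyl)oxy]-6-ethenyl-6-methyl-2-methylideneundec-10-enoate | C=C[C@](C)(CCC(O[Si](C)(C)C(C)(C)C)C=C)CCC(OC(C)=O)C(=C)C(=O)OC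
F2 | step 12 | methyl (6R)-3-acetoxy-6-ethenyl-9-hydroxy-6-methyl-2-methylideneundec-10-enoate | C=C[C@](C)(CCC(O)C=C)CCC(OC(C)=O)C(=C)C(=O)OC
F3 | step 12 | methyl (6S)-3-acetoxy-6-ethenyl-10-iodo-6-methyl-2-methylidene-9-oxoundecanoate | C=C[C@](C)(CCC(=O)C(C)I)CCC(OC(C)=O)C(=C)C(=O)OC
F4 | step 12 | methyl 3-acetoxy-5-[2-(iodomethyl)-1,3-dimethyl-4-oxocyclohexyl]-2-methylidenepentanoate (iodomethyl cis to the methyl on the quaternary ring carbon) | CC1C(=O)CC[C@](C)(CCC(OC(C)=O)C(=C)C(=O)OC)[C@H]1CI
F5 | step 12 | methyl (2Z)-2-(bromomethyl)-5-[2-(iodomethyl)-1,3-dimethyl-4-oxocyclohexyl]pent-2-enoate (same ring configuration as F4) | CC1C(=O)CC[C@](C)(CC/C=C(\CBr)C(=O)OC)[C@H]1CI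
F6 | step 5 | (2E)-1-chloro-3,7-dimethylocta-2,6-diene (geranyl chloride) | CC(C)=CCC/C(C)=C/CCl
F7 | step 5 | tert-butyldimethyl(penta-1,4-dien-3-yloxy)silane | C=CC(C=C)O[Si](C)(C)C(C)(C)C
F8 | step 5 | 9-{3-[(tert-butyldimethylsilyl)oxy]pent-4-en-1-yl}-9-borabicyclo[3.3.1]nonane | C=CC(CCB1C2CCCC1CCC2)O[Si](C)(C)C(C)(C)C
F9 | step 11 | methyl (2Z,6S)-2-(bromomethyl)-6-ethenyl-6-methyl-9-oxoundeca-2,10-dienoate | C=C[C@](C)(CCC(=O)C=C)CC/C=C(\CBr)C(=O)OC
F10 | step 11 | methyl (2Z,6S,9Z)-9-[(1,3,2-benzodioxaborol-2-yl)oxy]-2-(bromomethyl)-6-ethenyl-6-methylundeca-2,9-dienoate | C=C[C@](C)(CC/C(OB1Oc2ccccc2O1)=C/C)CC/C=C(\CBr)C(=O)OC
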